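The numbers in the tables are simulated for an exercise; the scatter is artificial.

The flat end of a yield curve tempts me to read a stalled catalyst and to hope for more from a longer time, but in the birch and ash runs the target stands still at a height that rises with the reagent charge. So I read the plateau as the end of the reagent, the limiting reagent, which starting material and second substrate share between them, one equivalent for each molecule converted.

| setting | birch | ash | autumn | noon |
|---|---|---|---|---|
| starting material | 0.20 M | 0.20 M | 0.20 M | 0.20 M |
| second substrate | 0.50 equiv | 0.50 equiv | 0.500 equiv | 0.500 equiv |
| reagent | 0.44 equiv | 0.75 equiv | 0.800 equiv | 0.960 equiv |
| precatalyst | 0.1 mol% | 0.1 mol% | 0.1 mol% | 0.1 mol% |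
| remark | run made earlier | run made earlier |  |  |
| time |  |  | 2.0 h | 2.0 h |

- birch (time / min: target / %, catalyst intermediate A / %, starting material / %): 10.0: 17.7, 0, 81.9; 30.0: 23.3, 0.5, 77.7; 50.0: 22.1, 0.5, 76.6; 80.0: 22.5, 0.6, 78.0
- ash (time / min: target / %, catalyst intermediate A / %, starting material / %): 10.0: 29.7, 0, 68.5; 30.0: 42.0, 0, 55.1; 50.0: 44.5, 0, 55.5; 80.0: 43.7, 1.4, 56.8

(standard deviation of a reading: 1 percentage point)

* which of these there is most of at the end, counted by the starting material in it, autumn (target / catalyst intermediate A / starting material)
* which of these there is most of at the end, counted by the starting material in it, noon (target / catalyst intermediate A / starting material)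
* how much there is at the end of the one of these that leads, in percent of the starting material charged: autumn
* how much there is at the end of the one of these that leads, in percent of the starting material charged: noon

Two extreme flasks can be done in the head. Let the second substrate take no reagent: the target then equals the charge, and target meets starting material at 0.5 equiv. Let the second substrate take its whole charge first: they meet at 1.00 equiv. Autumn with 0.800 equiv and noon with 0.960 equiv both stand above the first crossing and below the second, so the extremes leave both open.

A ratio read from a finished run places the real flask between them. With u and w the fractions of starting material and second substrate left at the end of a run, I define S as ln u divided by ln w, an effective selectivity factor averaged over that run and not a constant of the pair, and I assume that it carries over from ash to nearby charges. My own reckoning takes the last two ash readings, which put the target at 44.1%, so w is 38.2% and S is 0.604. Setting u to 0.5 gives 0.841 equiv, and this is what I carry: the crossing charge, the reagent charge at which target and starting material stand equal. Autumn lies below it and noon above it, so I expect starting material to lead in autumn and target in noon.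

The forecast holds that “the reagent is limiting, and 2 h is enough for it to run out”, and it takes the ratio as 0.55 where I take 0.604. It gives starting material leading autumn at 54% and target leading noon at 57%.

The flask gives starting material at 52.6% in autumn and target at 58.5% in noon, each on the expected side of the crossing charge. In autumn the making of target had half of its turnover behind it by 0.112 h, and at 1.00 h the reagent stood at 0.106% of its charge. After that the flask stayed as it was, with starting material at 52.6% after 20.0 h and 35% of the second substrate unused, so in this flask time buys nothing and the reagent charge is the setting to move.

    starting material + free catalyst ⇌ catalyst intermediate A (K = 3.20 M⁻¹, k = 19.0 M⁻¹ s⁻¹)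
    reagent + catalyst intermediate A → free catalyst + target (k = 26.0 M⁻¹ s⁻¹)
    second substrate + free catalyst ⇌ catalyst intermediate B (K = 12.0 M⁻¹, k = 9.20 M⁻¹ s⁻¹)
    reagent + catalyst intermediate B → free catalyst + second product (k = 26.0 M⁻¹ s⁻¹)
    precatalyst ⇌ free catalyst (K = 6.10, k = 0.0220 s⁻¹)

For a neighbour of autumn charged with 2.00 equiv of second substrate, the same assumed S puts the crossing charge at 1.86 equiv, well above its 0.800 equiv of reagent, so starting material should lead there. The computed flask ends with 79.2% starting material and 20.8% target.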